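## Retrosynthetic overview

1. The hydroxyquinone is unmasked last by Teuber oxidation of a 2-alkyl-4-chloro-5-methylresorcinol; the (S)-carbinol comes from a CBS reduction of the side-chain enone.
2. Key disconnection: the bond between the quaternary ring carbon (C3 of the cyclohexanone) and the side-chain CH2. It is formed in the same operation that enlarges a five-membered ring to the cyclohexanone: a silver salt opens a 6-chloro-6-methyl-1-siloxybicyclo[3.1.0]hexane to an O-silylated 2,3,4-trimethylcyclohexenone cation, which the dienol silane of the complete aryl side chain attacks at C3.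
3. Enabling feature: the strained C1–C5 fusion bond of the bicyclo[3.1.0]hexane (cyclopropane fused to the cyclopentane), flanked by the C1 siloxy oxygen and the endo C6–Cl bond. Its ionisation turns C6 into ring carbon C2 and C5 into the electrophilic C3, next to the C4 methyl stereocentre that steers the incoming side chain.
4. Ring order: arene (orcinol) and cyclopentene (2-methylcyclopent-2-en-1-one) are bought; cyclopropane by chlorocarbenoid addition; cyclohexanone by one-carbon ring enlargement in the key step; quinone by the final oxidation.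
5. The aryl fragment comes from orcinol by chlorination, directed ortho-metalation/allylation and cross-metathesis; C4 is set by asymmetric conjugate addition, C3 by the key step, the carbinol by the CBS reagent, C2 by equilibration.

Key step: step 10

Remark: the cyclohexanone is numbered C1 (carbonyl) to C6 throughout. Bicycle 4 is numbered from the siloxy bridgehead (C1), so C6, C5 and C4 of 4 become C2, C3 and C4 of the cyclohexanone.
Assumption: compounds 1, 5 and 12 and all reagents are commercial, and the copper ligand of step 1 is used in the enantiomer that gives the (R)-product.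

## Route

Step 1
Reactants: 1 2-methylcyclopent-2-en-1-one
Product: 3 (R)-tert-butyl[(2,3-dimethylcyclopent-1-en-1-yl)oxy]dimethylsilane, via magnesium enolate 2 (not isolated)
Conditions: MeMgBr (1.2 equiv), Cu(OTf)2 (3 mol %), chiral imidazolinium salt as N-heterocyclic carbene precursor (4 mol %), Et2O, −30 °C; then TBSOTf (1.3 equiv), −30 → 0 °C
Reagents that add atoms: methylmagnesium bromide C[Mg]Br; tert-butyldimethylsilyl trifluoromethanesulfonate CC(C)(C)[Si](C)(C)OS(=O)(=O)C(F)(F)F
Why: Copper-catalysed asymmetric conjugate addition of the Grignard reagent to the α-substituted enone sets the methyl stereocentre (R, fixed by the ligand enantiomer), and O-silylation of enolate 2 gives the tetrasubstituted silyl enol ether as a single regioisomer.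

Step 2
Reactants: 3 (R)-tert-butyl[(2,3-dimethylcyclopent-1-en-1-yl)oxy]dimethylsilane
Product: 4 (1S,4R,5S,6S)-1-[(tert-butyldimethylsilyl)oxy]-6-chloro-4,5,6-trimethylbicyclo[3.1.0]hexane (chlorine endo)
Conditions: CH3CHCl2 (3 equiv), n-BuLi (2 equiv, slow addition), Et2O, −40 °C; cold aq NaHCO3 work-up, no chromatography, kept below 0 °C and used directly
Reagents that add atoms: 1,1-dichloroethane CC(Cl)Cl
Why: α-Elimination of 1-lithio-1,1-dichloroethane gives a chloro(methyl)carbenoid that cyclopropanates the electron-rich enol ether ([2+1] halocarbenoid addition to a silyl enol ether) on the face anti to the C4 methyl group, which sets C1 and C5, and the usual syn preference of chlorine is expected to place it endo at C6, as the ring opening of step 10 requires.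

Step 3
Reactants: 5 orcinol (5-methylbenzene-1,3-diol)
Product: 6 4-chloro-5-methylbenzene-1,3-diol
Conditions: SO2Cl2 (1.0 equiv), Et2O, 0 °C
Reagents that add atoms: sulfuryl chloride O=S(=O)(Cl)Cl
Why: Electrophilic aromatic chlorination should occur at C4, ortho to one hydroxyl and para to the other, rather than at the more hindered C2 between the two hydroxyls.

Step 4
Reactants: 6 4-chloro-5-methylbenzene-1,3-diol
Product: 7 2-chloro-1,5-bis(methoxymethoxy)-3-methylbenzene
Conditions: MOMCl (2.5 equiv), iPr2NEt, CH2Cl2, 0 → 23 °C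
Reagents that add atoms: chloromethyl methyl ether COCCl
Why: Base-mediated O-alkylation installs two methoxymethyl ethers, which serve as the directing groups for the metalation of step 5.

Step 5
Reactants: 7 2-chloro-1,5-bis(methoxymethoxy)-3-methylbenzene
Product: 9 2-allyl-4-chloro-1,3-bis(methoxymethoxy)-5-methylbenzene, via aryllithium 8 (not isolated)
Conditions: n-BuLi (1.1 equiv), THF, 0 °C; then CuI (10 mol %), allyl bromide, −78 → 0 °C
Reagents that add atoms: allyl bromide C=CCBr
Why: Directed ortho-metalation takes place at the only position flanked by two methoxymethoxy groups, and copper-catalysed allylation of aryllithium 8 gives the 2-allyl arene.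

Step 6
Reactants: 9 2-allyl-4-chloro-1,3-bis(methoxymethoxy)-5-methylbenzene
Product: 10 2-allyl-4-chloro-5-methylbenzene-1,3-diol
Conditions: HCl (3 M aq, cat.), MeOH, 45 °C
Reagents that add atoms: none
Why: Acid-catalysed acetal exchange with methanol removes both methoxymethyl groups at a stage where no acid-sensitive functionality is present.

Step 7
Reactants: 10 2-allyl-4-chloro-5-methylbenzene-1,3-diol
Product: 11 2-allyl-1,3-bis[(tert-butyldimethylsilyl)oxy]-4-chloro-5-methylbenzene
Conditions: TBSOTf (2.4 equiv), 2,6-lutidine, CH2Cl2, 0 °C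
Reagents that add atoms: tert-butyldimethylsilyl trifluoromethanesulfonate CC(C)(C)[Si](C)(C)OS(=O)(=O)C(F)(F)F
Why: Silyl triflate silylation of the hindered phenols gives aryl silyl ethers that tolerate the Lewis-acidic key step and are removed by fluoride at the end.

Step 8
Reactants: 11 2-allyl-1,3-bis[(tert-butyldimethylsilyl)oxy]-4-chloro-5-methylbenzene; 12 3-methylbut-3-en-2-one
Product: 13 (E)-5-{2,6-bis[(tert-butyldimethylsilyl)oxy]-3-chloro-4-methylphenyl}-3-methylpent-3-en-2-one
Conditions: 12 (5 equiv), second-generation Hoveyda–Grubbs catalyst RuCl2(SIMes)(=CH-C6H4-2-OiPr) (5 mol %), CH2Cl2, 40 °C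
Reagents that add atoms: none
Why: Olefin cross-metathesis of the terminal alkene with the 1,1-disubstituted enone should give the trisubstituted enone under thermodynamic control, with the E isomer (aryl-methylene trans to the acyl group) favoured.

Step 9
Reactants: 13 (E)-5-{2,6-bis[(tert-butyldimethylsilyl)oxy]-3-chloro-4-methylphenyl}-3-methylpent-3-en-2-one
Product: 15 {[(3E)-5-{2,6-bis[(tert-butyldimethylsilyl)oxy]-3-chloro-4-methylphenyl}-3-methylpenta-1,3-dien-2-yl]oxy}trimethylsilane, via lithium dienolate 14 (not isolated)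
Conditions: LiN(iPr)2 (1.1 equiv), THF, −78 °C; then Me3SiCl, Et3N, −78 → 0 °C; pentane, filtration, used crude
Reagents that add atoms: chlorotrimethylsilane C[Si](C)(C)Cl
Why: Kinetic deprotonation of the enone at the α' methyl group gives cross-conjugated dienolate 14, and O-silylation (silyl enol ether formation) gives the 2-siloxydiene with the E alkene untouched.

Step 10
Reactants: 4 (1S,4R,5S,6S)-1-[(tert-butyldimethylsilyl)oxy]-6-chloro-4,5,6-trimethylbicyclo[3.1.0]hexane; 15 {[(3E)-5-{2,6-bis[(tert-butyldimethylsilyl)oxy]-3-chloro-4-methylphenyl}-3-methylpenta-1,3-dien-2-yl]oxy}trimethylsilane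
Product: 17 (E)-1-{(1S,6R)-3-[(tert-butyldimethylsilyl)oxy]-1,2,6-trimethylcyclohex-2-en-1-yl}-5-{2,6-bis[(tert-butyldimethylsilyl)oxy]-3-chloro-4-methylphenyl}-3-methylpent-3-en-2-one, via O-silylated cyclohexenone cation 16 (not isolated)
Conditions: 4 (1.3 equiv), AgN(SO2CF3)2 (1.3 equiv), 2,6-di-tert-butyl-4-methylpyridine (0.2 equiv), CH2Cl2, −78 °C, dark; then 15 (1.0 equiv, slow addition), −78 → −40 °C; Et3N, aq NaHCO3
Reagents that add atoms: none
Why: Proposed new method: AgN(SO2CF3)2 removes the endo chloride of 4 as AgCl while the C1–C5 fusion bond opens in a disrotatory (2π) cyclopropyl-to-allyl electrocyclic ring opening pushed by the C1 oxygen lone pair, so the five-membered ring is enlarged by C6 to the O-silylated 2,3,4-trimethylcyclohexenone cation 16 instead of collapsing to the enone as in the known halocarbene ring enlargement of silyl enol ethers, because the non-nucleophilic counter-ion does not take the silyl group. The CH2 terminus of dienol silane 15 then attacks C3 of 16 in a Mukaiyama–Michael bond formation (closest known reaction types: silver-assisted opening of halocyclopropanes with capture of the allyl cation, and silyl triflimide-promoted Mukaiyama–Michael additions that build quaternary carbons on hindered enones), and transfer of Me3Si to the triflimide leaves the side-chain enone. No ring is closed by cyclisation: the six-membered ring arises only by this one-carbon ring enlargement and emerges as the regiodefined silyl enol ether, which keeps the ring carbonyl masked (no retro-Michael, no competition in step 11) and C2 planar. The new quaternary centre C3 (S) is controlled by the C4 methyl group, which is pseudoaxial in the half-chair cation (A1,2 strain with the C3 methyl) and directs axial attack to the opposite face, as in conjugate additions to 4-substituted cyclohexenones. The step needs 1,4- over 1,2-attack (C1 is shielded by the silyl group), reaction at the unsubstituted terminal carbon of the dienol, and no second Michael closure or self-condensation of 15; these are secured by pre-forming the cation in slight excess at low temperature, the hindered base and the bulky ring silyl group.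

Step 11
Reactants: 17 (E)-1-{(1S,6R)-3-[(tert-butyldimethylsilyl)oxy]-1,2,6-trimethylcyclohex-2-en-1-yl}-5-{2,6-bis[(tert-butyldimethylsilyl)oxy]-3-chloro-4-methylphenyl}-3-methylpent-3-en-2-one
Product: 18 (2S,3E)-1-{(1S,6R)-3-[(tert-butyldimethylsilyl)oxy]-1,2,6-trimethylcyclohex-2-en-1-yl}-5-{2,6-bis[(tert-butyldimethylsilyl)oxy]-3-chloro-4-methylphenyl}-3-methylpent-3-en-2-ol
Conditions: (R)-2-methyl-CBS-oxazaborolidine (0.3 equiv), catecholborane (2 equiv), toluene, −78 °C; MeOH, aq NaHCO3
Reagents that add atoms: none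
Why: Corey–Bakshi–Shibata reduction with the (R)-oxazaborolidine delivers hydride to the only ketone present, the α-branched alkenyl group acting as the large substituent, so the (S)-allylic alcohol should result; any minor ring enantiomer from step 1 becomes a separable diastereomer here.

Step 12
Reactants: 18 (2S,3E)-1-{(1S,6R)-3-[(tert-butyldimethylsilyl)oxy]-1,2,6-trimethylcyclohex-2-en-1-yl}-5-{2,6-bis[(tert-butyldimethylsilyl)oxy]-3-chloro-4-methylphenyl}-3-methylpent-3-en-2-ol
Product: 19 (2R,3S,4R)-3-[(2S,3E)-5-(3-chloro-2,6-dihydroxy-4-methylphenyl)-2-hydroxy-3-methylpent-3-en-1-yl]-2,3,4-trimethylcyclohexan-1-one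
Conditions: Bu4NF (4 equiv), THF, 0 → 23 °C, argon; AcOH quench
Reagents that add atoms: none
Why: Fluoride-mediated desilylation cleaves the two aryl silyl ethers and the silyl enol ether, and the released ring ketone should equilibrate in the basic medium to the C2 epimer with the methyl group equatorial and cis to the C4 methyl (thermodynamic control of C2).

Step 13
Reactants: 19 (2R,3S,4R)-3-[(2S,3E)-5-(3-chloro-2,6-dihydroxy-4-methylphenyl)-2-hydroxy-3-methylpent-3-en-1-yl]-2,3,4-trimethylcyclohexan-1-one
Product: 20 2-chloro-5-hydroxy-6-{(2E,4S)-4-hydroxy-3-methyl-5-[(1S,2R,6R)-1,2,6-trimethyl-3-oxocyclohexyl]pent-2-en-1-yl}-3-methylcyclohexa-2,5-diene-1,4-dione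
Conditions: (KSO3)2NO (2.5 equiv), KH2PO4 buffer, acetone/H2O, 0 → 23 °C
Reagents that add atoms: potassium nitrosodisulfonate (Fremy's salt) [K+].[K+].[O]N(S(=O)(=O)[O-])S(=O)(=O)[O-]
Why: Teuber oxidation introduces oxygen at the only unsubstituted ring position, para to one hydroxyl and ortho to the other, so either phenoxyl radical should lead to the same 2-hydroxy-1,4-benzoquinone without touching the ketone, the alkene or the allylic alcohol.

## Compound list

1 | 2-methylcyclopent-2-en-1-one | CC1=CCCC1=O | starting material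
2 | bromomagnesium (3R)-2,3-dimethylcyclopent-1-en-1-olate | C[C@@H]1CCC(O[Mg]Br)=C1C | intermediate
3 | (R)-tert-butyl[(2,3-dimethylcyclopent-1-en-1-yl)oxy]dimethylsilane | C[C@@H]1CCC(O[Si](C)(C)C(C)(C)C)=C1C | intermediate
4 | (1S,4R,5S,6S)-1-[(tert-butyldimethylsilyl)oxy]-6-chloro-4,5,6-trimethylbicyclo[3.1.0]hexane (chlorine endo, cyclopropane anti to the C4 methyl) | C[C@@H]1CC[C@]2(O[Si](C)(C)C(C)(C)C)[C@@]1(C)[C@]2(C)Cl | intermediate
5 | orcinol (5-methylbenzene-1,3-diol) | Cc1cc(O)cc(O)c1 | starting material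
6 | 4-chloro-5-methylbenzene-1,3-diol | Cc1cc(O)cc(O)c1Cl | intermediate
7 | 2-chloro-1,5-bis(methoxymethoxy)-3-methylbenzene | COCOc1cc(C)c(Cl)c(OCOC)c1 | intermediate
8 | [3-chloro-2,6-bis(methoxymethoxy)-4-methylphenyl]lithium | COCOc1cc(C)c(Cl)c(OCOC)c1[Li] | intermediate
9 | 2-allyl-4-chloro-1,3-bis(methoxymethoxy)-5-methylbenzene | COCOc1cc(C)c(Cl)c(OCOC)c1CC=C | intermediate
10 | 2-allyl-4-chloro-5-methylbenzene-1,3-diol | Cc1cc(O)c(CC=C)c(O)c1Cl | intermediate
11 | 2-allyl-1,3-bis[(tert-butyldimethylsilyl)oxy]-4-chloro-5-methylbenzene | Cc1cc(O[Si](C)(C)C(C)(C)C)c(CC=C)c(O[Si](C)(C)C(C)(C)C)c1Cl | intermediate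
12 | 3-methylbut-3-en-2-one | CC(=O)C(C)=C | starting material
13 | (E)-5-{2,6-bis[(tert-butyldimethylsilyl)oxy]-3-chloro-4-methylphenyl}-3-methylpent-3-en-2-one | CC(=O)/C(C)=C/Cc1c(O[Si](C)(C)C(C)(C)C)cc(C)c(Cl)c1O[Si](C)(C)C(C)(C)C | intermediate
14 | lithium (3E)-5-{2,6-bis[(tert-butyldimethylsilyl)oxy]-3-chloro-4-methylphenyl}-3-methylpenta-1,3-dien-2-olate | [Li]OC(=C)/C(C)=C/Cc1c(O[Si](C)(C)C(C)(C)C)cc(C)c(Cl)c1O[Si](C)(C)C(C)(C)C | intermediate
15 | {[(3E)-5-{2,6-bis[(tert-butyldimethylsilyl)oxy]-3-chloro-4-methylphenyl}-3-methylpenta-1,3-dien-2-yl]oxy}trimethylsilane | C=C(O[Si](C)(C)C)/C(C)=C/Cc1c(O[Si](C)(C)C(C)(C)C)cc(C)c(Cl)c1O[Si](C)(C)C(C)(C)C | intermediate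
16 | O-(tert-butyldimethylsilyl) (4R)-2,3,4-trimethylcyclohex-2-en-1-one cation (1-siloxyallyl cation), bis(trifluoromethanesulfonyl)imide salt | C[C@@H]1CCC(=[O+][Si](C)(C)C(C)(C)C)C(C)=C1C.[N-](S(=O)(=O)C(F)(F)F)S(=O)(=O)C(F)(F)F | intermediate
17 | (E)-1-{(1S,6R)-3-[(tert-butyldimethylsilyl)oxy]-1,2,6-trimethylcyclohex-2-en-1-yl}-5-{2,6-bis[(tert-butyldimethylsilyl)oxy]-3-chloro-4-methylphenyl}-3-methylpent-3-en-2-one | Cc1cc(O[Si](C)(C)C(C)(C)C)c(C/C=C(\C)C(=O)C[C@@]2(C)[C@H](C)CCC(O[Si](C)(C)C(C)(C)C)=C2C)c(O[Si](C)(C)C(C)(C)C)c1Cl | intermediate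
18 | (2S,3E)-1-{(1S,6R)-3-[(tert-butyldimethylsilyl)oxy]-1,2,6-trimethylcyclohex-2-en-1-yl}-5-{2,6-bis[(tert-butyldimethylsilyl)oxy]-3-chloro-4-methylphenyl}-3-methylpent-3-en-2-ol | Cc1cc(O[Si](C)(C)C(C)(C)C)c(C/C=C(\C)[C@@H](O)C[C@@]2(C)[C@H](C)CCC(O[Si](C)(C)C(C)(C)C)=C2C)c(O[Si](C)(C)C(C)(C)C)c1Cl | intermediate
19 | (2R,3S,4R)-3-[(2S,3E)-5-(3-chloro-2,6-dihydroxy-4-methylphenyl)-2-hydroxy-3-methylpent-3-en-1-yl]-2,3,4-trimethylcyclohexan-1-one | Cc1cc(O)c(C/C=C(\C)[C@@H](O)C[C@@]2(C)[C@H](C)CCC(=O)[C@@H]2C)c(O)c1Cl | intermediate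
20 | 2-chloro-5-hydroxy-6-{(2E,4S)-4-hydroxy-3-methyl-5-[(1S,2R,6R)-1,2,6-trimethyl-3-oxocyclohexyl]pent-2-en-1-yl}-3-methylcyclohexa-2,5-diene-1,4-dione | CC1=C(Cl)C(=O)C(C/C=C(\C)[C@@H](O)C[C@@]2(C)[C@H](C)CCC(=O)[C@@H]2C)=C(O)C1=O | target

## Step count and risks

Total: 13 steps. Longest linear sequence: 11 steps (5 → 20, steps 3–9 and 10–13); the ring fragment 4 takes 2 steps.

Most likely to fail:

1. Step 10 (proposed new method). The congested bond formation at C3 may be outrun by loss of the silyl group from the cation (giving the enone), by proton loss from the cation, or by self-condensation of the dienol silane under the silyl triflimide that is released; an exo-chloro epimer of 4 would not ionise at all. The fallback uses known reactions, sets out from 4 (and uses 11) and comes back at 19. Warming 4 in toluene completes the known halocarbene ring enlargement to (R)-2,3,4-trimethylcyclohex-2-en-1-one F1. Hosomi–Sakurai conjugate allylation (allyltrimethylsilane, TiCl4, CH2Cl2, −78 °C, then equilibration of C2 with K2CO3/MeOH) should give (2R,3S,4R)-2,3,4-trimethyl-3-(prop-2-en-1-yl)cyclohexan-1-one F2, again by axial attack anti to the C4 methyl. Ozonolysis (O3, CH2Cl2, −78 °C; Me2S) gives 2-[(1S,2R,6R)-1,2,6-trimethyl-3-oxocyclohexyl]acetaldehyde F3. An aldehyde-selective asymmetric Nozaki–Hiyama–Kishi addition of 2-bromopropene (CrCl2, NiCl2 cat., chiral sulfonamide ligand) gives (2R,3S,4R)-3-[(2S)-2-hydroxy-3-methylbut-3-en-1-yl]-2,3,4-trimethylcyclohexan-1-one F4. Cross-metathesis of F4 with allyl arene 11 (second-generation Hoveyda–Grubbs catalyst) gives the bis-silyl ether (2R,3S,4R)-3-[(2S,3E)-5-{2,6-bis[(tert-butyldimethylsilyl)oxy]-3-chloro-4-methylphenyl}-2-hydroxy-3-methylpent-3-en-1-yl]-2,3,4-trimethylcyclohexan-1-one F5, and Bu4NF returns to the route at 19.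

2. Step 2. Carbenoid transfer to the tetrasubstituted enol ether may be sluggish, chlorine may be delivered to the exo position (an adduct that cannot ionise with ring enlargement), or the adduct may open prematurely during isolation. The fallback sets out from 3 and comes back at 17. Ethylidene transfer (Et2Zn, CH3CHI2, CH2Cl2, Furukawa conditions) gives 1-[(tert-butyldimethylsilyl)oxy]-4,5,6-trimethylbicyclo[3.1.0]hexane F6, of which either C6 epimer serves. Saegusa–Ito oxidative ring enlargement (FeCl3, DMF) gives (4R)-3-chloro-2,3,4-trimethylcyclohexan-1-one F7, and NaOAc in MeOH eliminates HCl to the enone F1 described above. F1 with TBSOTf (1.1 equiv) and 15 in CH2Cl2 (silyl triflate-promoted Mukaiyama–Michael addition with silyl transfer, the enone–silyl triflate adduct being the triflate counterpart of cation 16) then gives 17.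

3. Step 11. Facial discrimination between the α-branched alkenyl group and the neopentyl-type methylene group may be insufficient, or conjugate reduction may compete. The fallback sets out from 17 and comes back at 18. Unselective 1,2-reduction (iBu2AlH, toluene, −78 °C) gives 18 together with its carbinol epimer, (2R,3E)-1-{(1S,6R)-3-[(tert-butyldimethylsilyl)oxy]-1,2,6-trimethylcyclohex-2-en-1-yl}-5-{2,6-bis[(tert-butyldimethylsilyl)oxy]-3-chloro-4-methylphenyl}-3-methylpent-3-en-2-ol F8. The epimers are separated by chromatography, and F8 is re-oxidised to 17 with MnO2 and recycled.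

## Further compounds

F1 | step 10 | (R)-2,3,4-trimethylcyclohex-2-en-1-one | C[C@@H]1CCC(=O)C(C)=C1C
F2 | step 10 | (2R,3S,4R)-2,3,4-trimethyl-3-(prop-2-en-1-yl)cyclohexan-1-one | C=CC[C@@]1(C)[C@H](C)CCC(=O)[C@@H]1C
F3 | step 10 | 2-[(1S,2R,6R)-1,2,6-trimethyl-3-oxocyclohexyl]acetaldehyde | O=CC[C@@]1(C)[C@H](C)CCC(=O)[C@@H]1C
F4 | step 10 | (2R,3S,4R)-3-[(2S)-2-hydroxy-3-methylbut-3-en-1-yl]-2,3,4-trimethylcyclohexan-1-one | C=C(C)[C@@H](O)C[C@@]1(C)[C@H](C)CCC(=O)[C@@H]1C
F5 | step 10 | (2R,3S,4R)-3-[(2S,3E)-5-{2,6-bis[(tert-butyldimethylsilyl)oxy]-3-chloro-4-methylphenyl}-2-hydroxy-3-methylpent-3-en-1-yl]-2,3,4-trimethylcyclohexan-1-one | Cc1cc(O[Si](C)(C)C(C)(C)C)c(C/C=C(\C)[C@@H](O)C[C@@]2(C)[C@H](C)CCC(=O)[C@@H]2C)c(O[Si](C)(C)C(C)(C)C)c1Cl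
F6 | step 2 | 1-[(tert-butyldimethylsilyl)oxy]-4,5,6-trimethylbicyclo[3.1.0]hexane (4R, cyclopropane anti to the C4 methyl, C6 epimers) | C[C@@H]1CC[C@]2(O[Si](C)(C)C(C)(C)C)[C@@]1(C)C2C
F7 | step 2 | (4R)-3-chloro-2,3,4-trimethylcyclohexan-1-one (mixture at C2 and C3) | C[C@@H]1CCC(=O)C(C)C1(C)Cl
F8 | step 11 | (2R,3E)-1-{(1S,6R)-3-[(tert-butyldimethylsilyl)oxy]-1,2,6-trimethylcyclohex-2-en-1-yl}-5-{2,6-bis[(tert-butyldimethylsilyl)oxy]-3-chloro-4-methylphenyl}-3-methylpent-3-en-2-ol | Cc1cc(O[Si](C)(C)C(C)(C)C)c(C/C=C(\C)[C@H](O)C[C@@]2(C)[C@H](C)CCC(O[Si](C)(C)C(C)(C)C)=C2C)c(O[Si](C)(C)C(C)(C)C)c1Cl
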